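## Analysis of the target

Target 14 is a (2S)-flavanone. Ring A (C4a, C5, C6, C7, C8, C8a) is a phloroglucinol-type benzene with free OH at C5 and C7, ring C (O1, C2, C3, C4, C4a, C8a) is a dihydro-4-pyranone, and ring B is a 4-hydroxyphenyl group on C2. C6 carries an (E)-3,7-dimethylocta-1,6-dien-1-yl chain (C1' to C8').

There are two stereocenters, C2 (S) and the allylic C3' (S). They are eight bonds apart and cannot relay information, so each needs its own source. C3', with the C1'=C2' and C6'=C7' olefins, is the skeleton of the terpene diene 6; C2 has to be created.

C2 is the labile one. It is a benzylic ether carbon β to the C4 ketone, and base or hot acid opens ring C by a retro-oxa-Michael reaction and recloses it. Here that would give C2 epimers that differ only at a remote center and could not be expected to separate.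

Ring A adds a regiochemical problem: C6 and C8 are both activated CH positions and differ only in their neighbours (5-OH and 7-OH for C6, 7-OH and O1 for C8).

The chain is fragile in its own way. The o-hydroxystyrene (5-OH or 7-OH, C6, C1'=C2') is the tautomer of an o-quinone methide tethered by four carbons to the C6'=C7' olefin, so acid or heat invites ring closure between C1' and C6'/C7'. Olefin metathesis would close the 1,6-diene to a cyclopentene, and hydrogenolysis is excluded.

The feature the chosen strategy is tied to is the O1–C2(H)(aryl)–C3H2–C4(=O) segment of ring C. C2 is the β-carbon of the C4 carbonyl, so the C2–C1'' bond to ring B can be formed by conjugate addition to the C2=C3 enone of a 4-pyranone. This creates the stereocenter in the same event, as the last skeletal bond.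

The difficulty is therefore timing, not size: C6 must be addressed without C8, C2 must appear late and never see base, and three phenols must be unmasked without acid, strong base or hydrogen.

## Retrosynthetic reasoning

**14 from 13.** The last disconnection cuts only the O7–Si and O4'–Si bonds. Silyl ethers are chosen because their removal needs neither the acid that would protonate C2' of the styrene nor the base that would open ring C. The forward step liberates the phenols (the 5-OH is never protected) with C2 already in place, so it must be buffered.

**13 from 11 and 12 (key disconnection).** The C2–C1'' bond between ring C and ring B is cut, not the O1–C2 bond that the usual ring closure makes. This removes ring B and the labile stereocenter together and leaves chromone 11, in which ring C is a flat, achiral 4-pyranone. The C2=C3 double bond of 11 is a bond the target does not have, and it is kept on purpose through the earlier steps. While it is there, ring C cannot open, O1 stays tied into the ring (which is what distinguishes C8 from C6), and base can do no harm. The forward reaction has to add the aryl group of 12 to C2 from one face only, stop at the ketone, and leave the two olefins of the chain alone.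

**11 from 5 and 10.** The C6–C1' bond between two sp2 carbons is cut. Cutting here, and not at C1'=C2' or C2'–C3', keeps C3' and the whole C10 chain in one piece from the chiral pool. The E geometry becomes a property of boronate 10, which a stereoretentive cross-coupling transfers. Metathesis fails on the 1,6-diene, and a carbonyl olefination would need an α-branched, epimerisable C9 aldehyde. The forward reaction must couple at a carbon flanked by two oxygen substituents.

**10 from 6, 7 and 8.** The C1'–B bond is cut back to the terminal vinyl C–H of 6, which already contains C3' in the S configuration and both carbons of the future styrene. The forward reaction must borylate the monosubstituted olefin with E geometry, leave the trisubstituted olefin, and not move the double bond toward C3'.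

**5 from 3, and 3 from 1.** The C6–I bond is cut, then the O7–Si bond. Iodination is placed after silylation of O7 and with the 5-OH free, because a free, carbonyl-chelated 5-OH directs the electrophile to its ortho position C6, while C8 lies between an ether and O1. Chromone 1 supplies ring A, ring C and the O1/O5/O7 differentiation ready-made, so nothing is spent on building the ring system.

## Alternatives that were turned down

**Alternative 1:** the textbook chalcone route, disconnecting O1–C2 and the C2–C3 bond.
- Forward key step: aldol condensation (Claisen–Schmidt) of acetophenone A1 with aldehyde A2 to chalcone A3, then 6-endo oxa-Michael ring closure and acetal cleavage to 14.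
- Turned down, first, because the oxa-Michael closure of a simple 2'-hydroxychalcone is reversible under the conditions that effect it. C2 is then formed under thermodynamic control, and enantioselective variants need an extra activating ester on the α-carbon and its later removal.
- Second, A1 needs the chain on the carbon between the two protected oxygens, with the free hydroxyl para to it. Electrophilic substitution of such acetophenones goes ortho to the free hydroxyl, to the carbon that becomes C8, so the regiochemistry must be fought with extra protecting-group steps.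
- Third, the chain would meet strong base in the aldol step and acid in the acetal cleavage, and the sequence is longer.

**Alternative 2:** disconnection of C6–C1' last, on an intact (2S)-flavanone.
- Forward key step: 3 is arylated first (same catalysis as the chosen key step) to flavanone A4, which is iodinated at C6 to A5 and coupled with 10 to give 13.
- The step count is the same. It was turned down because this order puts the labile C2 center through two more steps. One is a cross-coupling in aqueous base next to the 5-OH of a flavanone, which are the conditions of retro-oxa-Michael equilibration.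
- Any loss of configuration gives a C2 epimer that differs from 13 only at a remote center. In the chosen order the same two steps are run on 3 and 5, which have no stereocenter to lose.

**Alternative 3:** biomimetic disconnection of C6–C1' to an aldehyde.
- Forward key step: ortho-hydroxyalkylation of 3 at C6 by (S)-citronellal A6, loss of water to the o-quinone methide A7, and 1,5-prototropy to 11, in one operation without iodide or boron.
- Turned down because A7 is a heterodiene (O5=C5–C6=C1') held four carbons from the C6'=C7' olefin. Intramolecular hetero-Diels–Alder closure of such aldehyde-derived quinone methides is a fast, irreversible competitor of the proton shift.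
- In addition, the first C–C bond can form at C8, para to the 5-OH. Saving two steps does not outweigh a branching that would consume the chiral chain.

Key step: step 5

Assumption (remark on the chemistry): the facial preference of the t-BuPyOX palladium catalyst for chromone 11 is taken to follow that known for cyclic enones, which calls for the R ligand to obtain 2S; if the sense is the opposite, the S ligand is used and nothing else changes.

## Route

Step 1
Reactants: 1 5,7-dihydroxy-4H-chromen-4-one; 2 chlorotri(propan-2-yl)silane
Product: 3 5-hydroxy-7-{[tri(propan-2-yl)silyl]oxy}-4H-chromen-4-one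
Conditions: 2 (1.05 equiv), imidazole (2.2 equiv), DMF, 0 °C to rt
Reagents that add atoms: chlorotri(propan-2-yl)silane (2), CC(C)[Si](Cl)(C(C)C)C(C)C
Why: Silylation of the free phenol; the 5-OH is locked in a hydrogen bond to the C4 carbonyl and is far less nucleophilic, so one equivalent of the bulky chlorosilane should react at O7 only. The triisopropylsilyl ether is chosen because it should tolerate methanol, aqueous phosphate and the key step and leaves with fluoride.

Step 2
Reactants: 3 5-hydroxy-7-{[tri(propan-2-yl)silyl]oxy}-4H-chromen-4-one; 4 benzyltrimethylammonium dichloroiodate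
Product: 5 5-hydroxy-6-iodo-7-{[tri(propan-2-yl)silyl]oxy}-4H-chromen-4-one
Conditions: 4 (1.05 equiv), CaCO3, CH2Cl2–MeOH (5:2), rt, dark
Reagents that add atoms: benzyltrimethylammonium dichloroiodate (4), C[N+](C)(C)Cc1ccccc1.Cl[I-]Cl
Why: Electrophilic aromatic iodination; with the 5-OH free and O7 etherified, phenols of this 5-hydroxy-7-alkoxy-4-pyranone type are iodinated by this reagent ortho to the free hydroxyl, at C6 and not at C8. CaCO3 takes up the HCl that would threaten the silyl ether, and one equivalent of reagent limits di-iodination.

Step 3
Reactants: 6 (3S)-3,7-dimethylocta-1,6-diene; 7 2-chloro-1,3,2-benzodioxaborole; 8 pinacol (2,3-dimethylbutane-2,3-diol)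
Product: 10 2-[(1E,3S)-3,7-dimethylocta-1,6-dien-1-yl]-4,4,5,5-tetramethyl-1,3,2-dioxaborolane, via catechol boronate 9 (not isolated)
Conditions: 7 (1.5 equiv), Pd2(dba)3 (2.5 mol%), (3,5-tBu2C6H3)2PtBu (6 mol%), LiOSO2CF3 (10 mol%), Cy2NMe, PhCF3, 70 °C; then 8, rt
Reagents that add atoms: 2-chloro-1,3,2-benzodioxaborole (7), ClB1Oc2ccccc2O1; pinacol (8), CC(C)(O)C(C)(C)O
Why: Boryl-Heck reaction (dehydrogenative borylation of a terminal alkene): the B–Cl bond adds oxidatively to zerovalent palladium, the unhindered vinyl group inserts with boron on C1', and β-hydride elimination from C1' gives the (E)-alkenyl boronate 9. The trisubstituted olefin is too hindered to insert, and C3' is untouched as long as elimination toward its tertiary C–H is avoided, which the bulky phosphine favours; exchange with 8 gives the bench-stable ester 10.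

Step 4
Reactants: 5 5-hydroxy-6-iodo-7-{[tri(propan-2-yl)silyl]oxy}-4H-chromen-4-one; 10 2-[(1E,3S)-3,7-dimethylocta-1,6-dien-1-yl]-4,4,5,5-tetramethyl-1,3,2-dioxaborolane
Product: 11 6-[(1E,3S)-3,7-dimethylocta-1,6-dien-1-yl]-5-hydroxy-7-{[tri(propan-2-yl)silyl]oxy}-4H-chromen-4-one
Conditions: 10 (1.3 equiv), Pd(OAc)2 (5 mol%), SPhos (10 mol%), K3PO4 (3 equiv), THF–H2O (10:1), 50 °C, argon
Reagents that add atoms: boronate 10, CC(C)=CCC[C@H](C)/C=C/B1OC(C)(C)C(C)(C)O1
Why: Suzuki–Miyaura coupling; SPhos is used because the iodide is flanked by two ortho oxygen substituents, and the coupling retains configuration at the alkenyl carbon, so the E geometry of 10 is carried over. The chromone has no stereocenter that the base could harm, and the 5-OH travels as its phenoxide and is recovered on work-up.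

Step 5
Reactants: 11 6-[(1E,3S)-3,7-dimethylocta-1,6-dien-1-yl]-5-hydroxy-7-{[tri(propan-2-yl)silyl]oxy}-4H-chromen-4-one; 12 (4-{[tert-butyl(dimethyl)silyl]oxy}phenyl)boronic acid
Product: 13 (2S)-2-(4-{[tert-butyl(dimethyl)silyl]oxy}phenyl)-6-[(1E,3S)-3,7-dimethylocta-1,6-dien-1-yl]-5-hydroxy-7-{[tri(propan-2-yl)silyl]oxy}-2,3-dihydro-4H-chromen-4-one
Conditions: 12 (2 equiv), Pd(OCOCF3)2 (5 mol%), (R)-t-BuPyOX [(R)-4-tert-butyl-2-(pyridin-2-yl)-4,5-dihydro-1,3-oxazole] (6 mol%), NH4PF6 (30 mol%), H2O (5 equiv), ClCH2CH2Cl, 60 °C
Reagents that add atoms: (4-{[tert-butyl(dimethyl)silyl]oxy}phenyl)boronic acid (12), CC(C)(C)[Si](C)(C)Oc1ccc(B(O)O)cc1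
Why: Transmetalation of 12 to the cationic t-BuPyOX-ligated divalent palladium gives an aryl–palladium species that binds the C2=C3 double bond of 11 and adds across it in a syn carbopalladation (aryl to C2, palladium to C3); the palladium enolate is then protonated by water, which releases 13 and the divalent catalyst, and β-hydride elimination to a flavone is excluded because the only β-hydrogen, on C2, is anti to palladium in the ring. The closest known reaction type is the palladium-catalysed asymmetric conjugate addition of arylboronic acids to chromones with pyridine–oxazoline ligands, an established entry to 2-arylchroman-4-ones, applied here to a chromone that carries the finished chain. No ring is closed; the step forms the C2–C1'' bond, the last bond of the skeleton. The new stereocenter C2 is controlled by the ligand alone: the tert-butyl group of the oxazoline blocks one enantioface of the bound enone, and with the R ligand the aryl group should be delivered to the Re face of C2, which is the 2S configuration; C3', eight bonds away, has no say. The step needs chemoselectivity for the enone over the C1'=C2' and C6'=C7' olefins, which is secured because the chromone is the only electron-poor, carbonyl-coordinating olefin, while the styrene is twisted between two ortho oxygen substituents and the other olefin is trisubstituted. It needs 1,4- rather than 1,2-addition, which the soft aryl–palladium species gives, and enough electrophilicity at C2 despite two donor oxygens on ring A, for which the hydrogen bond from the free 5-OH to the C4 carbonyl helps. The weakly acidic, base-free medium at 60 °C is also why the new C2 center should not equilibrate once formed.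

Step 6
Reactants: 13 (2S)-2-(4-{[tert-butyl(dimethyl)silyl]oxy}phenyl)-6-[(1E,3S)-3,7-dimethylocta-1,6-dien-1-yl]-5-hydroxy-7-{[tri(propan-2-yl)silyl]oxy}-2,3-dihydro-4H-chromen-4-one
Product: 14 (2S)-6-[(1E,3S)-3,7-dimethylocta-1,6-dien-1-yl]-5,7-dihydroxy-2-(4-hydroxyphenyl)-2,3-dihydro-4H-chromen-4-one
Conditions: Bu4NF (2.5 equiv), AcOH (3 equiv), THF, 0 °C to rt
Reagents that add atoms: none
Why: Fluoride-induced cleavage of the two aryl silyl ethers; acetic acid protonates the phenoxides as they form, so neither the retro-oxa-Michael opening of ring C at C2 nor an acid-promoted cyclisation of the o-hydroxystyrene should be triggered. No stereocenter is formed or touched.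

## Compound list

1 | 5,7-dihydroxy-4H-chromen-4-one | O=c1ccoc2cc(O)cc(O)c12 | starting material
2 | chlorotri(propan-2-yl)silane | CC(C)[Si](Cl)(C(C)C)C(C)C | starting material
3 | 5-hydroxy-7-{[tri(propan-2-yl)silyl]oxy}-4H-chromen-4-one | O=c1ccoc2cc(O[Si](C(C)C)(C(C)C)C(C)C)cc(O)c12 | intermediate
4 | benzyltrimethylammonium dichloroiodate | C[N+](C)(C)Cc1ccccc1.Cl[I-]Cl | starting material
5 | 5-hydroxy-6-iodo-7-{[tri(propan-2-yl)silyl]oxy}-4H-chromen-4-one | O=c1ccoc2cc(O[Si](C(C)C)(C(C)C)C(C)C)c(I)c(O)c12 | intermediate
6 | (3S)-3,7-dimethylocta-1,6-diene | C=C[C@@H](C)CCC=C(C)C | starting material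
7 | 2-chloro-1,3,2-benzodioxaborole | ClB1Oc2ccccc2O1 | starting material
8 | pinacol (2,3-dimethylbutane-2,3-diol) | CC(C)(O)C(C)(C)O | starting material
9 | 2-[(1E,3S)-3,7-dimethylocta-1,6-dien-1-yl]-1,3,2-benzodioxaborole | CC(C)=CCC[C@H](C)/C=C/B1Oc2ccccc2O1 | intermediate (not isolated)
10 | 2-[(1E,3S)-3,7-dimethylocta-1,6-dien-1-yl]-4,4,5,5-tetramethyl-1,3,2-dioxaborolane | CC(C)=CCC[C@H](C)/C=C/B1OC(C)(C)C(C)(C)O1 | intermediate
11 | 6-[(1E,3S)-3,7-dimethylocta-1,6-dien-1-yl]-5-hydroxy-7-{[tri(propan-2-yl)silyl]oxy}-4H-chromen-4-one | CC(C)=CCC[C@H](C)/C=C/c1c(O[Si](C(C)C)(C(C)C)C(C)C)cc2occc(=O)c2c1O | intermediate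
12 | (4-{[tert-butyl(dimethyl)silyl]oxy}phenyl)boronic acid | CC(C)(C)[Si](C)(C)Oc1ccc(B(O)O)cc1 | starting material
13 | (2S)-2-(4-{[tert-butyl(dimethyl)silyl]oxy}phenyl)-6-[(1E,3S)-3,7-dimethylocta-1,6-dien-1-yl]-5-hydroxy-7-{[tri(propan-2-yl)silyl]oxy}-2,3-dihydro-4H-chromen-4-one | CC(C)=CCC[C@H](C)/C=C/c1c(O[Si](C(C)C)(C(C)C)C(C)C)cc2c(c1O)C(=O)C[C@@H](c1ccc(O[Si](C)(C)C(C)(C)C)cc1)O2 | intermediate
14 | (2S)-6-[(1E,3S)-3,7-dimethylocta-1,6-dien-1-yl]-5,7-dihydroxy-2-(4-hydroxyphenyl)-2,3-dihydro-4H-chromen-4-one | CC(C)=CCC[C@H](C)/C=C/c1c(O)cc2c(c1O)C(=O)C[C@@H](c1ccc(O)cc1)O2 | target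

## Step count and least certain steps

Total step count: 6. Longest linear sequence: 5 steps (steps 1, 2, 4, 5 and 6, from 1 to 14); step 3 makes the side-chain fragment in one step from 6.

**Step 5 (key step).** The most likely failure is slow carbopalladation of the electron-rich, 5,7-dioxygenated chromone, so that protodeboronation of 12 outruns the addition. Binding of the cationic palladium centre at the 5-OH/C4=O chelating site, and erosion of facial selectivity by the crowded ring A, are the other risks. The fallback takes C2 from the chiral pool instead of making it, with known chemistry throughout. Purchased (2S)-naringenin F1 is silylated at O7 and O4' (TBSCl, imidazole; the chelated 5-OH stays free) to the bis-silyl ether F2. F2 is iodinated at C6 as in step 2 to iodide F3. F3 is coupled with boronate 10 under the mildest workable Suzuki–Miyaura conditions (Pd(OAc)2, SPhos, K3PO4, THF–H2O, rt) to the bis-silyl flavanone F4, which is desilylated as in step 6. This fallback sets out from 10 and comes back to the route at 14. Its own weak point is the exposure of C2 to base in the coupling, which is why it is not the main route.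

**Step 3.** The most likely failure is β-hydride elimination toward the tertiary C3'–H instead of C1'–H. That gives the allyl boronate and erases the stereocenter. In the fallback the boronate is made by alkyne hydroboration. Purchased (S)-citronellal F5 is converted in one pot into the terminal alkyne F6 by enol nonaflate formation and β-elimination (nonafluorobutanesulfonyl fluoride, phosphazene base). F6 is hydroborated with pinacolborane under Cp2Zr(H)Cl catalysis (syn addition, boron on the terminal carbon) to give 10. This fallback replaces 6 as the source of the chain: it sets out from purchased F5 instead of a numbered compound and comes back to the route at 10.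

**Step 4.** The most likely failure is slow oxidative addition and transmetalation at the doubly ortho-substituted iodide, so that protodeboronation of 10 and loss of the silyl ether in aqueous base take over. The fallback forms the same bond without boron, by a Mizoroki–Heck reaction of iodide 5 with diene 6 itself (Pd(OAc)2, Bu4NCl, NaHCO3, DMF, 70 °C). Insertion places the aryl group on the terminal carbon, and β-hydride elimination toward the benzylic hydrogen gives the conjugated E olefin. It sets out from 5 and 6 and comes back at 11; no new compound is made (F0).

**Step 6.** The most likely failure is epimerisation at C2 by retro-oxa-Michael opening if the fluoride medium becomes basic, or incomplete cleavage of the hindered O7 silyl ether. The fallback removes silicon before the stereocenter exists. Chromone 11 is desilylated under the same conditions to the chromone diol F7. The arylation of step 5 is then run on F7 with unprotected 4-hydroxyphenylboronic acid F8, which gives 14 directly, with no step after C2 is set. It sets out from 11 and comes back at 14.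

## Further compounds

F1 | step 5 | (2S)-5,7-dihydroxy-2-(4-hydroxyphenyl)-2,3-dihydro-4H-chromen-4-one ((2S)-naringenin, purchased) | O=C1C[C@@H](c2ccc(O)cc2)Oc2cc(O)cc(O)c21
F2 | step 5 | (2S)-7-{[tert-butyl(dimethyl)silyl]oxy}-2-(4-{[tert-butyl(dimethyl)silyl]oxy}phenyl)-5-hydroxy-2,3-dihydro-4H-chromen-4-one | O=C1C[C@@H](c2ccc(O[Si](C)(C)C(C)(C)C)cc2)Oc2cc(O[Si](C)(C)C(C)(C)C)cc(O)c21
F3 | step 5 | (2S)-7-{[tert-butyl(dimethyl)silyl]oxy}-2-(4-{[tert-butyl(dimethyl)silyl]oxy}phenyl)-5-hydroxy-6-iodo-2,3-dihydro-4H-chromen-4-one | O=C1C[C@@H](c2ccc(O[Si](C)(C)C(C)(C)C)cc2)Oc2cc(O[Si](C)(C)C(C)(C)C)c(I)c(O)c21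
F4 | step 5 | (2S)-7-{[tert-butyl(dimethyl)silyl]oxy}-2-(4-{[tert-butyl(dimethyl)silyl]oxy}phenyl)-6-[(1E,3S)-3,7-dimethylocta-1,6-dien-1-yl]-5-hydroxy-2,3-dihydro-4H-chromen-4-one | CC(C)=CCC[C@H](C)/C=C/c1c(O[Si](C)(C)C(C)(C)C)cc2c(c1O)C(=O)C[C@@H](c1ccc(O[Si](C)(C)C(C)(C)C)cc1)O2
F5 | step 3 | (3S)-3,7-dimethyloct-6-enal ((S)-citronellal, purchased) | C[C@@H](CCC=C(C)C)CC=O
F6 | step 3 | (3S)-3,7-dimethyloct-6-en-1-yne | C#C[C@@H](C)CCC=C(C)C
F0 | step 4 | none | none
F7 | step 6 | 6-[(1E,3S)-3,7-dimethylocta-1,6-dien-1-yl]-5,7-dihydroxy-4H-chromen-4-one | CC(C)=CCC[C@H](C)/C=C/c1c(O)cc2occc(=O)c2c1O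
F8 | step 6 | (4-hydroxyphenyl)boronic acid | OB(O)c1ccc(O)cc1
A1 | alternative 1 | 1-{6-hydroxy-2,4-bis(methoxymethoxy)-3-[(1E,3S)-3,7-dimethylocta-1,6-dien-1-yl]phenyl}ethan-1-one | CC(=O)c1c(O)cc(OCOC)c(/C=C/[C@@H](C)CCC=C(C)C)c1OCOC
A2 | alternative 1 | 4-(methoxymethoxy)benzaldehyde | COCOc1ccc(C=O)cc1
A3 | alternative 1 | (2E)-1-{6-hydroxy-2,4-bis(methoxymethoxy)-3-[(1E,3S)-3,7-dimethylocta-1,6-dien-1-yl]phenyl}-3-[4-(methoxymethoxy)phenyl]prop-2-en-1-one | COCOc1ccc(/C=C/C(=O)c2c(O)cc(OCOC)c(/C=C/[C@@H](C)CCC=C(C)C)c2OCOC)cc1
A4 | alternative 2 | (2S)-2-(4-{[tert-butyl(dimethyl)silyl]oxy}phenyl)-5-hydroxy-7-{[tri(propan-2-yl)silyl]oxy}-2,3-dihydro-4H-chromen-4-one | O=C1C[C@@H](c2ccc(O[Si](C)(C)C(C)(C)C)cc2)Oc2cc(O[Si](C(C)C)(C(C)C)C(C)C)cc(O)c21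
A5 | alternative 2 | (2S)-2-(4-{[tert-butyl(dimethyl)silyl]oxy}phenyl)-5-hydroxy-6-iodo-7-{[tri(propan-2-yl)silyl]oxy}-2,3-dihydro-4H-chromen-4-one | O=C1C[C@@H](c2ccc(O[Si](C)(C)C(C)(C)C)cc2)Oc2cc(O[Si](C(C)C)(C(C)C)C(C)C)c(I)c(O)c21
A6 | alternative 3 | (3S)-3,7-dimethyloct-6-enal ((S)-citronellal) | C[C@@H](CCC=C(C)C)CC=O
A7 | alternative 3 | 6-[(3S)-3,7-dimethyloct-6-en-1-ylidene]-7-{[tri(propan-2-yl)silyl]oxy}-4H-chromene-4,5(6H)-dione (o-quinone methide) | CC(C)=CCC[C@H](C)CC=C1C(=O)C2=C(OC=CC2=O)C=C1O[Si](C(C)C)(C(C)C)C(C)C
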